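**Plan**

- Retrosynthesis: the bond from C1 of ring B to its carboxyl carbon is cut first (aryl iodide + CO + water). Next comes the depside ester C(=O)–O bond between the ring A carbonyl and the C4 oxygen of ring B. Last come the C–I bond of ring B and the C1–carbonyl bond of ring A, the latter traced back to a formyl group.
- Forward: no ring is built, because both benzene rings are bought as 5-alkylresorcinols. Olivetol is formylated, 4-O-methylated, protected as the methoxymethyl (MOM) ether and oxidised to the ring A acid. 5-Propylresorcinol is dimethylated, mono-demethylated and iodinated para to the hydroxyl. The two halves are esterified, the MOM group is removed, and carbonylation ends the route.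
- Enabling feature: the free carboxyl at C1 of ring B lies between the C2 methoxy and the C6 propyl group, para to the C4 oxygen that carries the base-labile aryl ester to ring A. A C1–I bond in its place is inert to esterification and to acid, and becomes CO2H under weakly basic conditions, so no acid protecting group has to be removed beside the depside ester.
- Stereochemistry: the target has no stereocentre and no stereogenic double bond; only regiochemistry has to be controlled (C4 of olivetol, C4 of the ring B phenol).

Key step: step 10

Remark: the iodination in step 7 is assumed to favour the carbon para to the free hydroxyl of 9; the constitution of 10 would be confirmed by NOE before the fragments are joined.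

**Route**

Step 1
Reactants: 1 olivetol (5-pentylbenzene-1,3-diol)
Product: 3 2,4-dihydroxy-6-pentylbenzaldehyde, via iminium chloride 2 (not isolated)
Conditions: POCl3, DMF, 0 °C to rt; then H2O, 50 °C
Reagents that add atoms: N,N-dimethylformamide, CN(C)C=O; water, O
Why: Vilsmeier–Haack formylation, in which the chloroiminium ion made from DMF and POCl3 attacks the resorcinol at C4 (para to one hydroxyl, ortho to the other, the usual site for 5-alkylresorcinols) and water then hydrolyses iminium salt 2 to the aldehyde.

Step 2
Reactants: 3 2,4-dihydroxy-6-pentylbenzaldehyde
Product: 4 2-hydroxy-4-methoxy-6-pentylbenzaldehyde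
Conditions: MeI (1.1 equiv), K2CO3, acetone, rt
Reagents that add atoms: iodomethane, CI
Why: Williamson ether synthesis, selective because the 4-hydroxyl para to the formyl group is the more acidic and freely available one while the 2-hydroxyl is held in a hydrogen bond to the carbonyl oxygen.

Step 3
Reactants: 4 2-hydroxy-4-methoxy-6-pentylbenzaldehyde
Product: 5 4-methoxy-2-(methoxymethoxy)-6-pentylbenzaldehyde
Conditions: NaH, MOMCl, DMF, 0 °C to rt
Reagents that add atoms: chloromethyl methyl ether, COCCl
Why: Williamson-type O-alkylation to the methoxymethyl ether, in which full deprotonation by NaH breaks the chelate and the phenoxide displaces chloride from the reactive α-chloro ether.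

Step 4
Reactants: 5 4-methoxy-2-(methoxymethoxy)-6-pentylbenzaldehyde
Product: 6 4-methoxy-2-(methoxymethoxy)-6-pentylbenzoic acid
Conditions: NaClO2, NaH2PO4, 2-methyl-2-butene, t-BuOH/H2O, rt
Reagents that add atoms: sodium chlorite, [Na+].[O-]Cl=O
Why: Pinnick oxidation, in which chlorous acid converts the non-enolisable aldehyde into the acid in a buffer mild enough for the acetal, and 2-methyl-2-butene traps the hypochlorous acid that would otherwise chlorinate the electron-rich ring.

Step 5
Reactants: 7 5-propylresorcinol (5-propylbenzene-1,3-diol)
Product: 8 1,3-dimethoxy-5-propylbenzene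
Conditions: MeI (excess), K2CO3, acetone, reflux
Reagents that add atoms: iodomethane, CI
Why: Exhaustive Williamson methylation of both phenols, chosen so that the unsymmetrical monoether is reached cleanly in the next step instead of by a statistical mono-alkylation.

Step 6
Reactants: 8 1,3-dimethoxy-5-propylbenzene
Product: 9 3-methoxy-5-propylphenol
Conditions: NaSEt, DMF, 140 °C; then aq. HCl
Reagents that add atoms: none
Why: Nucleophilic (SN2) O-demethylation by thiolate, which stops after one methyl group because the phenoxide formed makes the remaining methoxy oxygen a far poorer leaving group, as is usual for resorcinol dimethyl ethers.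

Step 7
Reactants: 9 3-methoxy-5-propylphenol
Product: 10 4-iodo-3-methoxy-5-propylphenol
Conditions: NIS (1.0 equiv), TsOH·H2O (cat.), MeCN, 0 °C to rt, dark
Reagents that add atoms: N-iodosuccinimide, O=C1CCC(=O)N1I
Why: Electrophilic aromatic iodination with acid-activated NIS, expected to go mainly to C4 (para to the free hydroxyl, the stronger donor, and ortho to methoxy) while C2 between the two oxygens is the most crowded site, any isomer iodinated para to the methoxy group being removed by chromatography.

Step 8
Reactants: 6 4-methoxy-2-(methoxymethoxy)-6-pentylbenzoic acid; 10 4-iodo-3-methoxy-5-propylphenol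
Product: 11 4-iodo-3-methoxy-5-propylphenyl 4-methoxy-2-(methoxymethoxy)-6-pentylbenzoate
Conditions: DCC, DMAP (cat.), CH2Cl2, 0 °C to rt
Reagents that add atoms: none
Why: Steglich esterification, in which the carbodiimide-activated acid is relayed by DMAP as an acylpyridinium ion to the unhindered phenol under neutral conditions that leave the acetal and the aryl iodide untouched.

Step 9
Reactants: 11 4-iodo-3-methoxy-5-propylphenyl 4-methoxy-2-(methoxymethoxy)-6-pentylbenzoate
Product: 12 4-iodo-3-methoxy-5-propylphenyl 2-hydroxy-4-methoxy-6-pentylbenzoate
Conditions: TFA, CH2Cl2, 0 °C to rt; aqueous work-up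
Reagents that add atoms: none
Why: Acid-catalysed acetal cleavage of the methoxymethyl ether, eased by the ortho carbonyl that takes the freed hydroxyl into a hydrogen bond, while the doubly ortho-substituted aryl ester and the aryl iodide are inert to TFA at this temperature.

Step 10
Reactants: 12 4-iodo-3-methoxy-5-propylphenyl 2-hydroxy-4-methoxy-6-pentylbenzoate
Product: 13 4-[(2-hydroxy-4-methoxy-6-pentylbenzoyl)oxy]-2-methoxy-6-propylbenzoic acid
Conditions: Pd(OAc)2 (cat.), 1,1'-bis(diphenylphosphino)ferrocene (dppf), KOAc, CO (1 atm), DMSO/H2O, 70 °C; then 1 M HCl
Reagents that add atoms: carbon monoxide, [C-]#[O+]; water, O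
Why: Zerovalent palladium formed from Pd(OAc)2 and dppf inserts into the C1–I bond of ring B, CO inserts to give an aroyl complex of divalent palladium, and water deprotonated by acetate cleaves this complex to the carboxylate, returning zerovalent palladium while KOAc takes up the HI. The closest known reaction type is the palladium-catalysed hydroxycarbonylation of aryl iodides and triflates with a Pd(OAc)2/dppf/KOAc system in DMSO. One carbon–carbon bond is formed, no ring closes and no stereocentre arises. The step needs chemoselectivity for the C–I bond over the aryl ester and the free phenol: the only base is acetate, the ester carbonyl is shielded by the pentyl and hydroxyl groups on either side, and the hydrogen-bonded 2-hydroxyl of ring A is too poor a nucleophile to intercept the aroyl complex. The methoxy and propyl groups flanking C1 slow oxidative addition of the iodide but should not prevent it, and the wide bite angle of dppf favours CO insertion over reductive loss of iodine.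

**Compound list**

1 | olivetol (5-pentylbenzene-1,3-diol) | CCCCCc1cc(O)cc(O)c1 | starting material
2 | N-[(2,4-dihydroxy-6-pentylphenyl)methylidene]-N-methylmethanaminium chloride | CCCCCc1cc(O)cc(O)c1C=[N+](C)C.[Cl-] | intermediate
3 | 2,4-dihydroxy-6-pentylbenzaldehyde | CCCCCc1cc(O)cc(O)c1C=O | intermediate
4 | 2-hydroxy-4-methoxy-6-pentylbenzaldehyde | CCCCCc1cc(OC)cc(O)c1C=O | intermediate
5 | 4-methoxy-2-(methoxymethoxy)-6-pentylbenzaldehyde | CCCCCc1cc(OC)cc(OCOC)c1C=O | intermediate
6 | 4-methoxy-2-(methoxymethoxy)-6-pentylbenzoic acid | CCCCCc1cc(OC)cc(OCOC)c1C(=O)O | intermediate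
7 | 5-propylresorcinol (5-propylbenzene-1,3-diol) | CCCc1cc(O)cc(O)c1 | starting material
8 | 1,3-dimethoxy-5-propylbenzene | CCCc1cc(OC)cc(OC)c1 | intermediate
9 | 3-methoxy-5-propylphenol | CCCc1cc(O)cc(OC)c1 | intermediate
10 | 4-iodo-3-methoxy-5-propylphenol | CCCc1cc(O)cc(OC)c1I | intermediate
11 | 4-iodo-3-methoxy-5-propylphenyl 4-methoxy-2-(methoxymethoxy)-6-pentylbenzoate | CCCCCc1cc(OC)cc(OCOC)c1C(=O)Oc1cc(CCC)c(I)c(OC)c1 | intermediate
12 | 4-iodo-3-methoxy-5-propylphenyl 2-hydroxy-4-methoxy-6-pentylbenzoate | CCCCCc1cc(OC)cc(O)c1C(=O)Oc1cc(CCC)c(I)c(OC)c1 | intermediate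
13 | 4-[(2-hydroxy-4-methoxy-6-pentylbenzoyl)oxy]-2-methoxy-6-propylbenzoic acid | CCCCCc1cc(OC)cc(O)c1C(=O)Oc1cc(CCC)c(C(=O)O)c(OC)c1 | target

**Step count**

Total: 10 steps. Longest linear sequence: 7 steps (steps 1–4 and 8–10, from olivetol); the ring B branch (steps 5–7) joins at step 8.

**Steps most likely to fail**

1. Step 10 (hydroxycarbonylation). What may go wrong: acetate- or hydroxide-mediated cleavage of the aryl ester, assisted by partial deprotonation of the neighbouring 2-hydroxyl, or reductive loss of iodine because CO insertion and capture are slow at the crowded C1. Fallback, setting out from 12: the carbonylation is run without water in dry toluene with benzyl alcohol as the nucleophile (Pd(OAc)2, Xantphos, CO, Et3N, 80 °C). This should give benzyl 4-[(2-hydroxy-4-methoxy-6-pentylbenzoyl)oxy]-2-methoxy-6-propylbenzoate F1. Hydrogenolysis of the benzyl ester (H2, Pd/C, EtOAc, rt), to which aryl esters are inert, then comes back to the route at 13.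

2. Step 7 (iodination). What may go wrong: poor regioselectivity between the carbon para to the hydroxyl and the carbon para to the methoxy group, together with over-iodination of the doubly activated ring. Fallback, setting out from 9: nitrosation (NaNO2, aqueous propionic acid, 0 °C), which is reliably para to a phenolic hydroxyl, should give 3-methoxy-4-nitroso-5-propylphenol F2. Hydrogenation (H2, Pd/C, MeOH) gives 4-amino-3-methoxy-5-propylphenol F3. Diazotisation (NaNO2, aq. H2SO4, 0 °C) gives 4-hydroxy-2-methoxy-6-propylbenzenediazonium hydrogen sulfate F4, which is treated with KI without isolation (Sandmeyer-type iodo-dediazoniation) and comes back to the route at 10 with the iodine position fixed by the nitrogen.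

3. Step 8 (esterification). What may go wrong: rearrangement of the activated acid to the unreactive N-acylurea before the slow acyl transfer at the doubly ortho-substituted carbonyl. Fallback, setting out from 6: cyanuric fluoride and pyridine in CH2Cl2 should convert the acid into 4-methoxy-2-(methoxymethoxy)-6-pentylbenzoyl fluoride F5, a small acyl donor that generates no HCl and so spares the acetal. F5 is then stirred with phenol 10 and K2CO3 in MeCN and comes back to the route at 11.

**Further compounds**

F1 | step 10 | benzyl 4-[(2-hydroxy-4-methoxy-6-pentylbenzoyl)oxy]-2-methoxy-6-propylbenzoate | CCCCCc1cc(OC)cc(O)c1C(=O)Oc1cc(CCC)c(C(=O)OCc2ccccc2)c(OC)c1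
F2 | step 7 | 3-methoxy-4-nitroso-5-propylphenol | CCCc1cc(O)cc(OC)c1N=O
F3 | step 7 | 4-amino-3-methoxy-5-propylphenol | CCCc1cc(O)cc(OC)c1N
F4 | step 7 | 4-hydroxy-2-methoxy-6-propylbenzenediazonium hydrogen sulfate | CCCc1cc(O)cc(OC)c1[N+]#N.OS(=O)(=O)[O-]
F5 | step 8 | 4-methoxy-2-(methoxymethoxy)-6-pentylbenzoyl fluoride | CCCCCc1cc(OC)cc(OCOC)c1C(F)=O
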